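**Plan**

1. Numbering: ring C1 (C(OH)CH3), C2 (CH bearing side chain C1′–C5′), C3 (quaternary, CH3 + 4-methylpent-3-enyl), C4 (CHBr), C5, C6.
2. Cuts, in retrosynthetic order: C3′ carbinol with C4′=C5′ (reductive opening of a Sharpless epoxy iodide), C2′–C3′ (B-alkyl Suzuki), C1–CH3 (Grignard), C4–Br (SN2 on an alcohol made from a ketone), C3–CH2 of the homoprenyl chain (enolate alkylation, key), C3–CH3 (enolate methylation), C2–C1′ (asymmetric 1,4-vinylation).
3. Enabling feature: quaternary C3 lies between C4, whose bromide is a latent ketone, and C2. With C4=O, a C5=C6 double bond and a ketal at C1 (a p-benzoquinone monoketal skeleton), C3 is the only enolisable ring atom. The whole C6 chain can therefore be attached there, anti to the C2 vinyl group.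
4. Forward: the six-membered ring is bought as the quinone monoketal and never closed. It is decorated in the order C2 vinyl, C3 methyl, C3 homoprenyl, C5=C6 saturation, C4 OH then Br, C1 ketone then methyl carbinol. The side chain is then grown from the vinyl group.
5. Stereochemistry: C2 from Rh/(R)-BINAP; C3 by 1,2-induction from C2; C4 from CBS reduction followed by inversion; C1 from equatorial Grignard attack enforced by the axial C3 methyl group; C3′ from Sharpless epoxidation with D-(−)-DIPT.

Key step: step 5

Assumption: Rh/(R)-BINAP is taken to attack the quinone monoketal with the facial sense known for 2-cyclohexenone, and (S)-Me-CBS to treat the quaternary α-carbon as the large group.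

**Step 1**
Reactants: 1 5-bromo-2-methylpent-2-ene
Product: 2 5-iodo-2-methylpent-2-ene
Conditions: NaI (3 equiv), acetone, reflux
Reagents that add atoms: sodium iodide, [Na+].[I-]
Why: Finkelstein exchange, driven by precipitation of NaBr, turns the commercial bromide into the softer and faster iodide needed for C-alkylation; no stereocentre is involved.

**Step 2**
Reactants: 3 but-2-yn-1-ol
Product: 5 (Z)-3-iodobut-2-en-1-ol, via cyclic alkenylalanate 4 (not isolated)
Conditions: Red-Al, THF, 0 °C to rt; then I2, THF, −78 to 0 °C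
Reagents that add atoms: iodine, II
Why: Hydroxyl-directed trans-hydroalumination of the propargylic alcohol puts aluminium on C3 inside a five-membered alanate, and iodinolysis with retention should give only the (Z)-alkenyl iodide.

**Step 3**
Reactants: 6 4,4-dimethoxycyclohexa-2,5-dien-1-one
Product: 7 (5R)-5-ethenyl-4,4-dimethoxycyclohex-2-en-1-one
Conditions: CH2=CHBF3K (1.2 equiv), [Rh(cod)2]BF4 (3 mol %), (R)-BINAP (3.5 mol %), Et3N, toluene/H2O, 23–40 °C
Reagents that add atoms: potassium vinyltrifluoroborate, C=C[B-](F)(F)F.[K+]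
Why: Hayashi–Miyaura rhodium-catalysed asymmetric 1,4-addition of an alkenyltrifluoroborate, a reaction type established on quinone-monoketal dienones; the achiral dienone gains a single stereocentre (C2 of the target) whose sense is set by the BINAP ligand.

**Step 4**
Reactants: 7 (5R)-5-ethenyl-4,4-dimethoxycyclohex-2-en-1-one
Product: 9 (5S,6S)-5-ethenyl-4,4-dimethoxy-6-methylcyclohex-2-en-1-one, via lithium dienolate 8 (not isolated)
Conditions: LDA (1.05 equiv), THF, −78 °C; MeI, −78 to −20 °C
Reagents that add atoms: iodomethane, CI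
Why: Kinetic α′-deprotonation and enolate methylation of a cyclohexenone should place methyl trans to vinyl, but this centre is planarised again in step 5, so only the order of the two alkylations matters.

**Step 5**
Reactants: 9 (5S,6S)-5-ethenyl-4,4-dimethoxy-6-methylcyclohex-2-en-1-one; 2 5-iodo-2-methylpent-2-ene
Product: 11 (5S,6S)-5-ethenyl-4,4-dimethoxy-6-methyl-6-(4-methylpent-3-en-1-yl)cyclohex-2-en-1-one, via lithium dienolate 10 (not isolated)
Conditions: LDA (1.15 equiv), THF, −78 to −10 °C; DMPU (5 equiv), 2 (2.5 equiv), −78 °C to rt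
Reagents that add atoms: none
Why: LDA removes the only enolisable proton of 9 (H-6; C2 and C3 are vinylic and the γ-carbon C4 is a ketal carbon without hydrogen), and the tetrasubstituted α-carbon of the cross-conjugated dienolate 10 displaces iodide from 2 in an SN2 C-alkylation. The closest known reaction type is the sequential kinetic α′-dialkylation of cyclohex-2-enones (Stork–Danheiser type, as practised on 6-methylcarvone) that builds a quaternary carbon next to a C5 substituent. No ring is closed. The new quaternary stereocentre is controlled by the adjacent C5 vinyl group, held pseudoaxial by A(1,2) strain with the C6 methyl group and by the flanking ketal, so the iodide is attacked from the opposite face and the homoprenyl chain ends trans to vinyl; putting methyl in first and homoprenyl second therefore fixes (6S). The step needs C- over O-alkylation (soft iodide, lithium counter-ion, DMPU), substitution over E2 of the homoallylic iodide (excess 2, cold start) and a single regioisomer, which the C2=C3 double bond and the ketal guarantee; over-alkylation is impossible because 11 has no α-hydrogen.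

**Step 6**
Reactants: 11 (5S,6S)-5-ethenyl-4,4-dimethoxy-6-methyl-6-(4-methylpent-3-en-1-yl)cyclohex-2-en-1-one
Product: 13 (2S,3S)-3-ethenyl-4,4-dimethoxy-2-methyl-2-(4-methylpent-3-en-1-yl)cyclohexan-1-one, via dimethylphenylsilyl enol ether 12 (not isolated)
Conditions: [(Ph3P)CuH]6 (cat.), PhMe2SiH (1.5 equiv), toluene, rt; then K2CO3 (cat.), MeOH/H2O, 0 °C
Reagents that add atoms: none
Why: Copper hydride (Stryker-type) conjugate reduction attacks only the electron-poor enone C=C and leaves the vinyl group, the trisubstituted alkene and the ketal untouched; no stereocentre is formed.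

**Step 7**
Reactants: 13 (2S,3S)-3-ethenyl-4,4-dimethoxy-2-methyl-2-(4-methylpent-3-en-1-yl)cyclohexan-1-one
Product: 14 (1R,2S,3S)-3-ethenyl-4,4-dimethoxy-2-methyl-2-(4-methylpent-3-en-1-yl)cyclohexan-1-ol
Conditions: (S)-Me-CBS (0.5 equiv), catecholborane (2 equiv), toluene, −78 to −40 °C; aq. NaOH work-up
Reagents that add atoms: none
Why: Corey–Bakshi–Shibata reduction with the quaternary C2 as large and C6H2 as small group should deliver hydride to the face carrying the C2 methyl and C3 vinyl groups, giving the (1R)-alcohol (OH cis to the homoprenyl chain) by reagent control in a conformationally mobile ring; catecholborane at low temperature does not hydroborate the alkenes.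

**Step 8**
Reactants: 14 (1R,2S,3S)-3-ethenyl-4,4-dimethoxy-2-methyl-2-(4-methylpent-3-en-1-yl)cyclohexan-1-ol
Product: 15 (2S,3S,4R)-2-ethenyl-4-hydroxy-3-methyl-3-(4-methylpent-3-en-1-yl)cyclohexan-1-one
Conditions: PPTS (0.2 equiv), acetone/H2O (10:1), rt
Reagents that add atoms: water, O
Why: Mild acid-catalysed ketal hydrolysis, placed before the bromination so that no ketal oxygen can take part transannularly at the carbinol carbon; it is too mild to enolise the new α-vinyl ketone, and aromatisation is blocked by the quaternary carbon.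

**Step 9**
Reactants: 15 (2S,3S,4R)-2-ethenyl-4-hydroxy-3-methyl-3-(4-methylpent-3-en-1-yl)cyclohexan-1-one
Product: 16 (2S,3S,4S)-4-bromo-2-ethenyl-3-methyl-3-(4-methylpent-3-en-1-yl)cyclohexan-1-one
Conditions: CBr4 (2 equiv), PPh3 (2.2 equiv), 2,6-lutidine (0.5 equiv), toluene, 0 to 70 °C
Reagents that add atoms: tetrabromomethane, BrC(Br)(Br)Br
Why: Appel reaction, in which bromide displaces the axial oxyphosphonium group with inversion, as known for axial neopentylic cyclohexanols, to give the equatorial (4S)-bromide; the ring oxygen function is a ketone at this stage and cannot form a 1,4-ether bridge.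

**Step 10**
Reactants: 16 (2S,3S,4S)-4-bromo-2-ethenyl-3-methyl-3-(4-methylpent-3-en-1-yl)cyclohexan-1-one
Product: 17 (1R,2S,3S,4S)-4-bromo-2-ethenyl-1,3-dimethyl-3-(4-methylpent-3-en-1-yl)cyclohexan-1-ol
Conditions: MeMgBr (2 equiv), LaCl3·2LiCl (0.3 equiv), THF, −78 to −30 °C; aq. NH4Cl
Reagents that add atoms: methylmagnesium bromide, C[Mg]Br
Why: Lanthanide-assisted Grignard 1,2-addition. In the chair with Br, vinyl and homoprenyl equatorial the axial C3 methyl group blocks axial attack (as in 3,3,5-trimethylcyclohexanone), so methyl should enter equatorially and leave the axial (1R)-OH cis to the C3 methyl group; low basicity avoids enolisation and E2.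

**Step 11**
Reactants: 17 (1R,2S,3S,4S)-4-bromo-2-ethenyl-1,3-dimethyl-3-(4-methylpent-3-en-1-yl)cyclohexan-1-ol; 5 (Z)-3-iodobut-2-en-1-ol
Product: 19 (1R,2S,3S,4S)-4-bromo-2-[(3Z)-5-hydroxy-3-methylpent-3-en-1-yl]-1,3-dimethyl-3-(4-methylpent-3-en-1-yl)cyclohexan-1-ol, via B-alkyl-9-BBN 18 (not isolated)
Conditions: 9-BBN (2.2 equiv), THF, rt to 45 °C; then 5, PdCl2(dppf) (5 mol %), AsPh3 (10 mol %), Cs2CO3 (3 equiv), DMF/H2O, rt
Reagents that add atoms: none
Why: 9-BBN hydroborates the monosubstituted alkene in preference to the trisubstituted one, and the B-alkyl Suzuki–Miyaura coupling keeps the (Z)-geometry of 5; the secondary neopentylic bromide is not activated by Pd(dppf) at rt.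

**Step 12**
Reactants: 19 (1R,2S,3S,4S)-4-bromo-2-[(3Z)-5-hydroxy-3-methylpent-3-en-1-yl]-1,3-dimethyl-3-(4-methylpent-3-en-1-yl)cyclohexan-1-ol
Product: 20 (1R,2S,3S,4S)-4-bromo-2-{2-[(2S,3R)-3-(hydroxymethyl)-2-methyloxiran-2-yl]ethyl}-1,3-dimethyl-3-(4-methylpent-3-en-1-yl)cyclohexan-1-ol
Conditions: Ti(OiPr)4 (0.2 equiv), D-(−)-DIPT (0.25 equiv), t-BuOOH (2 equiv, decane), 4 Å MS, CH2Cl2, −20 °C
Reagents that add atoms: tert-butyl hydroperoxide, CC(C)(C)OO
Why: Sharpless asymmetric epoxidation touches only the allylic-alcohol alkene, and with D-(−)-tartrate a (Z)-3-methylalk-2-en-1-ol (nerol type) should give the (2R,3S)-epoxy alcohol, which sets the future C3′ centre under reagent control.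

**Step 13**
Reactants: 20 (1R,2S,3S,4S)-4-bromo-2-{2-[(2S,3R)-3-(hydroxymethyl)-2-methyloxiran-2-yl]ethyl}-1,3-dimethyl-3-(4-methylpent-3-en-1-yl)cyclohexan-1-ol
Product: 21 (1R,2S,3S,4S)-4-bromo-2-{2-[(2S,3S)-3-(iodomethyl)-2-methyloxiran-2-yl]ethyl}-1,3-dimethyl-3-(4-methylpent-3-en-1-yl)cyclohexan-1-ol
Conditions: I2, PPh3, imidazole, CH2Cl2, 0 °C
Reagents that add atoms: iodine, II
Why: Garegg–Samuelsson (Appel-type) iodination converts only the primary alcohol; the tertiary ring alcohol and the epoxide stay intact, and the descriptor change at the oxirane CH is only a priority effect.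

**Step 14**
Reactants: 21 (1R,2S,3S,4S)-4-bromo-2-{2-[(2S,3S)-3-(iodomethyl)-2-methyloxiran-2-yl]ethyl}-1,3-dimethyl-3-(4-methylpent-3-en-1-yl)cyclohexan-1-ol
Product: 22 (1R,2S,3S,4S)-4-bromo-2-[(3S)-3-hydroxy-3-methylpent-4-en-1-yl]-1,3-dimethyl-3-(4-methylpent-3-en-1-yl)cyclohexan-1-ol
Conditions: activated Zn dust, EtOH, 60 °C; aq. NH4Cl
Reagents that add atoms: none
Why: Zinc-mediated reductive β-elimination of a 2,3-epoxy iodide (Boord-type) opens the oxirane to the tertiary allylic alcohol without touching the C3′–O bond, so (3′S) is retained; the unactivated secondary bromide is inert to zinc.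

**Compound list**

1 | 5-bromo-2-methylpent-2-ene | CC(C)=CCCBr | starting material
2 | 5-iodo-2-methylpent-2-ene | CC(C)=CCCI | intermediate
3 | but-2-yn-1-ol | CC#CCO | starting material
4 | sodium cyclic alkenylalanate from 3 and Red-Al | CC1=CCO[Al-]1(OCCOC)OCCOC.[Na+] | intermediate
5 | (Z)-3-iodobut-2-en-1-ol | C/C(I)=C/CO | intermediate
6 | 4,4-dimethoxycyclohexa-2,5-dien-1-one | COC1(OC)C=CC(=O)C=C1 | starting material
7 | (5R)-5-ethenyl-4,4-dimethoxycyclohex-2-en-1-one | C=C[C@H]1CC(=O)C=CC1(OC)OC | intermediate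
8 | lithium dienolate of 7 | C=C[C@H]1C=C([O-])C=CC1(OC)OC.[Li+] | intermediate
9 | (5S,6S)-5-ethenyl-4,4-dimethoxy-6-methylcyclohex-2-en-1-one | C=C[C@H]1[C@H](C)C(=O)C=CC1(OC)OC | intermediate
10 | lithium dienolate of 9 | C=C[C@H]1C(C)=C([O-])C=CC1(OC)OC.[Li+] | intermediate
11 | (5S,6S)-5-ethenyl-4,4-dimethoxy-6-methyl-6-(4-methylpent-3-en-1-yl)cyclohex-2-en-1-one | C=C[C@H]1[C@](C)(CCC=C(C)C)C(=O)C=CC1(OC)OC | intermediate
12 | dimethylphenylsilyl enol ether of 13 | C=C[C@H]1[C@](C)(CCC=C(C)C)C(O[Si](C)(C)c2ccccc2)=CCC1(OC)OC | intermediate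
13 | (2S,3S)-3-ethenyl-4,4-dimethoxy-2-methyl-2-(4-methylpent-3-en-1-yl)cyclohexan-1-one | C=C[C@H]1[C@](C)(CCC=C(C)C)C(=O)CCC1(OC)OC | intermediate
14 | (1R,2S,3S)-3-ethenyl-4,4-dimethoxy-2-methyl-2-(4-methylpent-3-en-1-yl)cyclohexan-1-ol | C=C[C@H]1[C@](C)(CCC=C(C)C)[C@H](O)CCC1(OC)OC | intermediate
15 | (2S,3S,4R)-2-ethenyl-4-hydroxy-3-methyl-3-(4-methylpent-3-en-1-yl)cyclohexan-1-one | C=C[C@H]1[C@](C)(CCC=C(C)C)[C@H](O)CCC1=O | intermediate
16 | (2S,3S,4S)-4-bromo-2-ethenyl-3-methyl-3-(4-methylpent-3-en-1-yl)cyclohexan-1-one | C=C[C@H]1[C@](C)(CCC=C(C)C)[C@@H](Br)CCC1=O | intermediate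
17 | (1R,2S,3S,4S)-4-bromo-2-ethenyl-1,3-dimethyl-3-(4-methylpent-3-en-1-yl)cyclohexan-1-ol | C=C[C@H]1[C@](C)(CCC=C(C)C)[C@@H](Br)CC[C@@]1(C)O | intermediate
18 | B-alkyl-9-BBN adduct of 17 (boron on the terminal side-chain carbon) | C1CC2CCCC(C1)B2CC[C@H]1[C@](C)(CCC=C(C)C)[C@@H](Br)CC[C@@]1(C)O | intermediate
19 | (1R,2S,3S,4S)-4-bromo-2-[(3Z)-5-hydroxy-3-methylpent-3-en-1-yl]-1,3-dimethyl-3-(4-methylpent-3-en-1-yl)cyclohexan-1-ol | OC/C=C(/C)CC[C@H]1[C@](C)(CCC=C(C)C)[C@@H](Br)CC[C@@]1(C)O | intermediate
20 | (1R,2S,3S,4S)-4-bromo-2-{2-[(2S,3R)-3-(hydroxymethyl)-2-methyloxiran-2-yl]ethyl}-1,3-dimethyl-3-(4-methylpent-3-en-1-yl)cyclohexan-1-ol | OC[C@H]1O[C@@]1(C)CC[C@H]1[C@](C)(CCC=C(C)C)[C@@H](Br)CC[C@@]1(C)O | intermediate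
21 | (1R,2S,3S,4S)-4-bromo-2-{2-[(2S,3S)-3-(iodomethyl)-2-methyloxiran-2-yl]ethyl}-1,3-dimethyl-3-(4-methylpent-3-en-1-yl)cyclohexan-1-ol | IC[C@H]1O[C@@]1(C)CC[C@H]1[C@](C)(CCC=C(C)C)[C@@H](Br)CC[C@@]1(C)O | intermediate
22 | (1R,2S,3S,4S)-4-bromo-2-[(3S)-3-hydroxy-3-methylpent-4-en-1-yl]-1,3-dimethyl-3-(4-methylpent-3-en-1-yl)cyclohexan-1-ol | C=C[C@@](C)(O)CC[C@H]1[C@](C)(CCC=C(C)C)[C@@H](Br)CC[C@@]1(C)O | target

**Step count**

Total step count: 14. Longest linear sequence: 12 steps (steps 3–14, from 6).

**Steps most likely to fail**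

1. **Step 9 (bromination).** E2 loss of the activated axial oxygen toward the neighbouring CH2, or a Wagner–Meerwein shift from the adjacent quaternary carbon, may outrun backside attack of bromide at the neopentylic carbon.
   - Fallback, from 15 back to 16: activation and substitution are separated.
   - Tf2O and pyridine in CH2Cl2 at −78 °C give the axial triflate (1R,2S,3S)-3-ethenyl-2-methyl-2-(4-methylpent-3-en-1-yl)-4-oxocyclohexyl trifluoromethanesulfonate F1, which is isolated cold.
   - F1 is then displaced in a second operation by a poorly solvated bromide (Bu4NBr, toluene, 0 °C to rt). Substitution can thus run far below the temperature at which the phosphonium route eliminates.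

2. **Step 5 (key alkylation).** C-alkylation of the hindered tetrasubstituted dienolate by an unactivated iodide may be slow, so dehydroiodination of the homoallylic iodide and O-alkylation take over.
   - Fallback, from 9 back to 11: the same dienolate 10 is quenched with the much more reactive propargyl bromide. This gives the propargyl ketone (5S,6S)-5-ethenyl-4,4-dimethoxy-6-methyl-6-(prop-2-yn-1-yl)cyclohex-2-en-1-one F2, formed at the same bond with the same facial control.
   - Ruthenium-catalysed anti-Markovnikov hydration of the terminal alkyne (CpRu–phosphine catalyst, acetone/H2O) gives the aldehyde 3-[(1S,6S)-6-ethenyl-5,5-dimethoxy-1-methyl-2-oxocyclohex-3-en-1-yl]propanal F3.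
   - Wittig olefination with isopropylidenetriphenylphosphorane at −78 °C, which reacts at the aldehyde and not at the hindered enone, delivers 11.

3. **Step 7 (ketone reduction).** The reduction may stall or show poor facial selectivity, because the ketone is flanked by a quaternary carbon and the ring is conformationally mobile, so catalyst and substrate bias may be mismatched.
   - Fallback, from 13 back to 14: a biocatalytic reduction with an NADPH-dependent ketoreductase (short-chain dehydrogenase/reductase class). The enzyme is chosen from a panel for the (1R)-alcohol, with isopropanol or glucose/glucose dehydrogenase recycling in buffer/DMSO.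
   - Alkenes and ketal are left untouched, and no compound outside the list is formed (F0).

**Further compounds**

F1 | step 9 | (1R,2S,3S)-3-ethenyl-2-methyl-2-(4-methylpent-3-en-1-yl)-4-oxocyclohexyl trifluoromethanesulfonate | C=C[C@H]1[C@](C)(CCC=C(C)C)[C@H](OS(=O)(=O)C(F)(F)F)CCC1=O
F2 | step 5 | (5S,6S)-5-ethenyl-4,4-dimethoxy-6-methyl-6-(prop-2-yn-1-yl)cyclohex-2-en-1-one | C=C[C@H]1[C@](C)(CC#C)C(=O)C=CC1(OC)OC
F3 | step 5 | 3-[(1S,6S)-6-ethenyl-5,5-dimethoxy-1-methyl-2-oxocyclohex-3-en-1-yl]propanal | C=C[C@H]1[C@](C)(CCC=O)C(=O)C=CC1(OC)OC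
F0 | step 7 | none | none
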